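**Retrosynthetic overview**

1. Sanggenone H 18 ← removal of three MOM ethers from the (2S)-flavanone 17.
2. 17 ← ring C closed last by forming C3–C4: enantioselective rhodium-catalysed 6-endo hydroacylation of the achiral aldehyde enol ether 16, which also sets C2, the only stereocentre.
3. Enabling feature: C2 of ring C carries only O1, the ring B aryl carbon and C3, so C2–C3 can be carried as the 1,1-disubstituted enol ether O1–C2(=C3H2)–ring B; O1 holds it ortho to the C4 formyl group on ring A, C3 lies six atoms from C4, and the alkene has no allylic hydrogen.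
4. 16 ← methylenation of aryl ester 13 (C4 carried as CH2OTBS, then unmasked and oxidised); 13 ← ring A phenol 11 (from 2,4,6-trihydroxybenzaldehyde) + ring B chromene acid 7.
5. 7 ← the pyran ring of the chromene is formed first, by propargyl ether Claisen rearrangement/oxa-6π closure on methyl 2,4-dihydroxybenzoate; the ester blocks the other ortho position.

Key step: step 12

Assumption: the sense of induction of DTBM-SEGPHOS on this substrate class is not known; the route is written for the ligand enantiomer that gives the (2S)-flavanone. Flavanone numbering (O1, C2, C3, C4, C4a, C5–C8, C8a) is used throughout.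

**Route**

Step 1
Reactants: 1 methyl 2,4-dihydroxybenzoate
Product: 2 methyl 2-hydroxy-4-(methoxymethoxy)benzoate
Conditions: MOMCl (1.05 equiv), iPr2NEt, CH2Cl2, 0 °C to rt
Reagents that add atoms: chloromethyl methyl ether (MOMCl), COCCl
Why: Williamson-type O-alkylation should take only the 4-OH, because the 2-OH is hydrogen-bonded to the ester carbonyl and much less nucleophilic.

Step 2
Reactants: 2 methyl 2-hydroxy-4-(methoxymethoxy)benzoate
Product: 3 methyl 4-(methoxymethoxy)-2-[(2-methylbut-3-yn-2-yl)oxy]benzoate
Conditions: 3-chloro-3-methylbut-1-yne, DBU, CuCl2·2H2O (cat.), MeCN, 0 °C to rt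
Reagents that add atoms: 3-chloro-3-methylbut-1-yne, CC(C)(Cl)C#C
Why: Copper-catalysed propargylic etherification should alkylate the hindered, hydrogen-bonded phenol under mild base, where thermal carbonate conditions are sluggish.

Step 3
Reactants: 3 methyl 4-(methoxymethoxy)-2-[(2-methylbut-3-yn-2-yl)oxy]benzoate
Product: 6 methyl 5-(methoxymethoxy)-2,2-dimethyl-2H-chromene-8-carboxylate, via ortho-allenylphenol 4 (not isolated), via ortho-quinone methide 5 (not isolated)
Conditions: N,N-diethylaniline, 190 °C
Reagents that add atoms: none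
Why: The aryl propargyl ether Claisen rearrangement can deliver the allenyl group only to the free ortho carbon, since the other bears the ester; 1,5-hydrogen shift and oxa-6π electrocyclisation should then give the 2,2-dimethylchromene.

Step 4
Reactants: 6 methyl 5-(methoxymethoxy)-2,2-dimethyl-2H-chromene-8-carboxylate
Product: 7 5-(methoxymethoxy)-2,2-dimethyl-2H-chromene-8-carboxylic acid
Conditions: LiOH, THF/MeOH/H2O, 50 °C; then 1 M HCl to pH 4, 0 °C
Reagents that add atoms: lithium hydroxide, [Li+].[OH-]
Why: Ester saponification; cold acidification to pH 4 only should spare the MOM ether and the chromene.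

Step 5
Reactants: 8 2,4,6-trihydroxybenzaldehyde
Product: 9 2-hydroxy-4,6-bis(methoxymethoxy)benzaldehyde
Conditions: MOMCl (2.1 equiv), iPr2NEt, CH2Cl2, 0 °C to rt
Reagents that add atoms: chloromethyl methyl ether (MOMCl), COCCl
Why: O-Alkylation should stop after two MOM groups, because the remaining hydroxyl is hydrogen-bonded to the formyl group.

Step 6
Reactants: 9 2-hydroxy-4,6-bis(methoxymethoxy)benzaldehyde
Product: 10 2-(hydroxymethyl)-3,5-bis(methoxymethoxy)phenol
Conditions: NaBH4, THF/MeOH, 0 °C; neutral aqueous work-up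
Reagents that add atoms: none
Why: Borohydride reduction of the aldehyde; an acid-free work-up should avoid ortho-quinone methide formation from the electron-rich salicyl alcohol.

Step 7
Reactants: 10 2-(hydroxymethyl)-3,5-bis(methoxymethoxy)phenol
Product: 11 2-{[(tert-butyldimethylsilyl)oxy]methyl}-3,5-bis(methoxymethoxy)phenol
Conditions: TBSCl (1.05 equiv), imidazole, CH2Cl2/DMF, −20 to 0 °C
Reagents that add atoms: tert-butyldimethylsilyl chloride (TBSCl), CC(C)(C)[Si](C)(C)Cl
Why: With one equivalent at low temperature the primary benzylic alcohol should be silylated in preference to the phenol, as in the selective silylation of salicyl alcohols.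

Step 8
Reactants: 7 5-(methoxymethoxy)-2,2-dimethyl-2H-chromene-8-carboxylic acid; 11 2-{[(tert-butyldimethylsilyl)oxy]methyl}-3,5-bis(methoxymethoxy)phenol
Product: 13 2-{[(tert-butyldimethylsilyl)oxy]methyl}-3,5-bis(methoxymethoxy)phenyl 5-(methoxymethoxy)-2,2-dimethyl-2H-chromene-8-carboxylate, via O-acylisourea 12 (not isolated)
Conditions: DCC, DMAP (cat.), CH2Cl2, 0 °C to rt
Reagents that add atoms: none
Why: Steglich esterification; DMAP should transfer the acyl group from the O-acylisourea to the phenol under neutral conditions that leave the MOM and TBS ethers untouched.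

Step 9
Reactants: 13 2-{[(tert-butyldimethylsilyl)oxy]methyl}-3,5-bis(methoxymethoxy)phenyl 5-(methoxymethoxy)-2,2-dimethyl-2H-chromene-8-carboxylate
Product: 14 tert-butyl{[2-({1-[5-(methoxymethoxy)-2,2-dimethyl-2H-chromen-8-yl]ethenyl}oxy)-4,6-bis(methoxymethoxy)phenyl]methoxy}dimethylsilane
Conditions: Cp2TiMe2 (3 equiv), toluene/THF, 65 °C, dark; filtration through basic alumina
Reagents that add atoms: dimethyltitanocene (Cp2TiMe2), C[Ti](C)(C1C=CC=C1)C1C=CC=C1
Why: Petasis methylenation of the aryl ester by titanocene methylidene should give the aryl 1-arylvinyl ether under non-acidic conditions; the aldehyde carbon is masked as CH2OTBS because a free formyl group would be methylenated first.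

Step 10
Reactants: 14 tert-butyl{[2-({1-[5-(methoxymethoxy)-2,2-dimethyl-2H-chromen-8-yl]ethenyl}oxy)-4,6-bis(methoxymethoxy)phenyl]methoxy}dimethylsilane
Product: 15 [2-({1-[5-(methoxymethoxy)-2,2-dimethyl-2H-chromen-8-yl]ethenyl}oxy)-4,6-bis(methoxymethoxy)phenyl]methanol
Conditions: TBAF, THF, 0 °C; chromatography on Et3N-treated silica, used at once
Reagents that add atoms: none
Why: Fluoride desilylation is basic, so the acid-labile enol ether should survive.

Step 11
Reactants: 15 [2-({1-[5-(methoxymethoxy)-2,2-dimethyl-2H-chromen-8-yl]ethenyl}oxy)-4,6-bis(methoxymethoxy)phenyl]methanol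
Product: 16 2-({1-[5-(methoxymethoxy)-2,2-dimethyl-2H-chromen-8-yl]ethenyl}oxy)-4,6-bis(methoxymethoxy)benzaldehyde
Conditions: MnO2 (activated, excess), solid K2CO3, CH2Cl2, rt
Reagents that add atoms: none
Why: Neutral heterogeneous oxidation of the electron-rich benzylic alcohol should stop at the aldehyde and leave the enol ether and the chromene alone.

Step 12
Reactants: 16 2-({1-[5-(methoxymethoxy)-2,2-dimethyl-2H-chromen-8-yl]ethenyl}oxy)-4,6-bis(methoxymethoxy)benzaldehyde
Product: 17 (2S)-5,7-bis(methoxymethoxy)-2-[5-(methoxymethoxy)-2,2-dimethyl-2H-chromen-8-yl]-2,3-dihydro-4H-chromen-4-one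
Conditions: [Rh(cod)Cl]2 (2.5 mol %), DTBM-SEGPHOS (5.5 mol %, enantiomer chosen for the configuration of 17), NaB[3,5-(CF3)2C6H3]4 (6 mol %), 4 Å MS, 1,4-dioxane, 60 °C
Reagents that add atoms: none
Why: Proposed new method: a cationic bisphosphine complex of monovalent rhodium should insert into the formyl C–H bond of 16, the acyl hydride of trivalent rhodium should bind the enol ether, transfer hydride to the substituted carbon C2 and place rhodium on the terminal carbon C3 in a seven-membered acyl–alkyl rhodacycle, and C–C reductive elimination should then form the C3–C4 bond. The closest known reaction type is the rhodium-catalysed enantioselective intramolecular hydroacylation of 1,1-disubstituted alkenes held ortho to an aryl aldehyde (2-(1-substituted vinyl)benzaldehydes to 3-substituted indanones, 2-(2-substituted allyl)benzaldehydes to 3-substituted tetralones, N-(1-substituted vinyl)indole-2-carbaldehydes to dihydropyrroloindolones); new here are the aryl enol ether as the alkene and the chroman-4-one as the ring formed. Ring C closes in the 6-endo-trig mode with respect to the enol ether, the acyl carbon bonding to the CH2 terminus. The C2 stereocentre is set in the hydride transfer by the chiral bisphosphine, which must present the Re face of C2 to the Rh–H bond to give the (2S) product. The step needs endo over exo regioselectivity (against the 2-aryl-2-methylbenzofuran-3-one) and must outrun decarbonylation: the 1,1-disubstitution should secure the first, since hydride transfer to CH2 would put rhodium on a fully substituted carbon, and the lack of allylic hydrogen (no alkene isomerisation), the short O1 tether and the two ortho oxygen substituents that crowd the aryl migration needed for CO loss are relied on for the second.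

Step 13
Reactants: 17 (2S)-5,7-bis(methoxymethoxy)-2-[5-(methoxymethoxy)-2,2-dimethyl-2H-chromen-8-yl]-2,3-dihydro-4H-chromen-4-one
Product: 18 Sanggenone H, (2S)-5,7-dihydroxy-2-(5-hydroxy-2,2-dimethyl-2H-chromen-8-yl)-2,3-dihydro-4H-chromen-4-one
Conditions: 3 M aq. HCl, MeOH, 40 °C; ee to be checked by chiral HPLC
Reagents that add atoms: none
Why: Acid-catalysed acetal exchange with methanol should remove all three MOM groups; mild acid is chosen because the C2 configuration is lost mainly by base-induced ring opening to the chalcone, and the 2,2-dimethylchromene should tolerate dilute methanolic HCl.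

**Compound list**

1 | methyl 2,4-dihydroxybenzoate | COC(=O)c1ccc(O)cc1O | starting material
2 | methyl 2-hydroxy-4-(methoxymethoxy)benzoate | COC(=O)c1ccc(OCOC)cc1O | intermediate
3 | methyl 4-(methoxymethoxy)-2-[(2-methylbut-3-yn-2-yl)oxy]benzoate | COC(=O)c1ccc(OCOC)cc1OC(C)(C)C#C | intermediate
4 | methyl 2-hydroxy-4-(methoxymethoxy)-3-(3-methylbuta-1,2-dien-1-yl)benzoate (ortho-allenylphenol) | COC(=O)c1ccc(OCOC)c(C=C=C(C)C)c1O | intermediate
5 | methyl 4-(methoxymethoxy)-5-(3-methylbut-2-en-1-ylidene)-6-oxocyclohexa-1,3-diene-1-carboxylate (ortho-quinone methide) | COC(=O)C1=CC=C(OCOC)C(=CC=C(C)C)C1=O | intermediate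
6 | methyl 5-(methoxymethoxy)-2,2-dimethyl-2H-chromene-8-carboxylate | COC(=O)c1ccc(OCOC)c2C=CC(C)(C)Oc12 | intermediate
7 | 5-(methoxymethoxy)-2,2-dimethyl-2H-chromene-8-carboxylic acid | OC(=O)c1ccc(OCOC)c2C=CC(C)(C)Oc12 | intermediate
8 | 2,4,6-trihydroxybenzaldehyde | O=Cc1c(O)cc(O)cc1O | starting material
9 | 2-hydroxy-4,6-bis(methoxymethoxy)benzaldehyde | O=Cc1c(O)cc(OCOC)cc1OCOC | intermediate
10 | 2-(hydroxymethyl)-3,5-bis(methoxymethoxy)phenol | OCc1c(O)cc(OCOC)cc1OCOC | intermediate
11 | 2-{[(tert-butyldimethylsilyl)oxy]methyl}-3,5-bis(methoxymethoxy)phenol | CC(C)(C)[Si](C)(C)OCc1c(O)cc(OCOC)cc1OCOC | intermediate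
12 | N,N'-dicyclohexyl-O-[5-(methoxymethoxy)-2,2-dimethyl-2H-chromene-8-carbonyl]isourea | C1CCCCC1NC(=NC1CCCCC1)OC(=O)c1ccc(OCOC)c2C=CC(C)(C)Oc12 | intermediate
13 | 2-{[(tert-butyldimethylsilyl)oxy]methyl}-3,5-bis(methoxymethoxy)phenyl 5-(methoxymethoxy)-2,2-dimethyl-2H-chromene-8-carboxylate | CC(C)(C)[Si](C)(C)OCc1c(OC(=O)c2ccc(OCOC)c3C=CC(C)(C)Oc23)cc(OCOC)cc1OCOC | intermediate
14 | tert-butyl{[2-({1-[5-(methoxymethoxy)-2,2-dimethyl-2H-chromen-8-yl]ethenyl}oxy)-4,6-bis(methoxymethoxy)phenyl]methoxy}dimethylsilane | CC(C)(C)[Si](C)(C)OCc1c(OC(=C)c2ccc(OCOC)c3C=CC(C)(C)Oc23)cc(OCOC)cc1OCOC | intermediate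
15 | [2-({1-[5-(methoxymethoxy)-2,2-dimethyl-2H-chromen-8-yl]ethenyl}oxy)-4,6-bis(methoxymethoxy)phenyl]methanol | OCc1c(OC(=C)c2ccc(OCOC)c3C=CC(C)(C)Oc23)cc(OCOC)cc1OCOC | intermediate
16 | 2-({1-[5-(methoxymethoxy)-2,2-dimethyl-2H-chromen-8-yl]ethenyl}oxy)-4,6-bis(methoxymethoxy)benzaldehyde | O=Cc1c(OC(=C)c2ccc(OCOC)c3C=CC(C)(C)Oc23)cc(OCOC)cc1OCOC | intermediate
17 | (2S)-5,7-bis(methoxymethoxy)-2-[5-(methoxymethoxy)-2,2-dimethyl-2H-chromen-8-yl]-2,3-dihydro-4H-chromen-4-one | CC1(C)C=Cc2c(OCOC)ccc([C@@H]3CC(=O)c4c(OCOC)cc(OCOC)cc4O3)c2O1 | intermediate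
18 | Sanggenone H, (2S)-5,7-dihydroxy-2-(5-hydroxy-2,2-dimethyl-2H-chromen-8-yl)-2,3-dihydro-4H-chromen-4-one | CC1(C)C=Cc2c(O)ccc([C@@H]3CC(=O)c4c(O)cc(O)cc4O3)c2O1 | target

**Step count**

Total: 13 steps. Longest linear sequence: 10 steps (steps 1–4, then 8–13); the ring A branch (steps 5–7) joins at step 8.

**Steps most likely to fail**

Step 12 (the proposed new method). The acyl rhodium hydride may lose CO and end as an inactive rhodium carbonyl, closure may occur in the exo sense, or facial discrimination in the hydride transfer may be poor. The fallback sets out from 16 and comes back at 17, uses known chemistry and still closes ring C at C3–C4. A thiol-catalysed radical-chain hydroacylation (polarity-reversal catalysis: tert-dodecanethiol, AIBN, chlorobenzene, 80 °C) should add the aroyl radical 6-endo to the CH2 terminus. The benzylic, oxygen-bearing C2 radical then takes hydrogen from the thiol without facial control, which should give racemic 5,7-bis(methoxymethoxy)-2-[5-(methoxymethoxy)-2,2-dimethyl-2H-chromen-8-yl]-2,3-dihydro-4H-chromen-4-one F1. Kinetic resolution of F1 by asymmetric transfer hydrogenation (RuCl(p-cymene)[(R,R)-TsDPEN] or its antipode, whichever consumes the (2R)-ketone; HCO2H/Et3N, EtOAc, rt, stopped near half conversion) should reduce the (2R)-ketone to the cis-alcohol (2R,4R)-5,7-bis(methoxymethoxy)-2-[5-(methoxymethoxy)-2,2-dimethyl-2H-chromen-8-yl]-3,4-dihydro-2H-chromen-4-ol F2. The unreacted (2S)-ketone is 17 and should be separable from F2 by chromatography.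

Step 2. O-Alkylation of the hydrogen-bonded phenol flanked by the ester may be slow, and the tertiary propargylic chloride may lose HCl to the enyne instead. The fallback sets out from 2 and comes back at 6, bypassing 3. Heating 2 with 3-methylbut-2-enal, PhB(OH)2 and propionic acid in toluene with removal of water should hydroxyalkylate the only free ortho carbon through a boron template; the resulting ortho-quinone methide should close by oxa-6π electrocyclisation to the chromene. This fallback makes no compound outside the list (F0).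

Step 7. Silylation may also occur at the phenol, and the electron-rich salicyl alcohol may decompose through ortho-quinone methide formation on handling. The fallback sets out from 10 and comes back at 11. Exhaustive silylation (TBSCl, 2.5 equiv, imidazole, DMF) should give tert-butyl({2-[(tert-butyldimethylsilyl)oxy]-4,6-bis(methoxymethoxy)phenyl}methoxy)dimethylsilane F3. Selective methanolysis of the aryl silyl ether of F3 (K2CO3, MeOH, 0 °C), in which phenoxide is the better leaving group, should return 11.

**Further compounds**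

F1 | step 12 | rac-5,7-bis(methoxymethoxy)-2-[5-(methoxymethoxy)-2,2-dimethyl-2H-chromen-8-yl]-2,3-dihydro-4H-chromen-4-one | CC1(C)C=Cc2c(OCOC)ccc(C3CC(=O)c4c(OCOC)cc(OCOC)cc4O3)c2O1
F2 | step 12 | (2R,4R)-5,7-bis(methoxymethoxy)-2-[5-(methoxymethoxy)-2,2-dimethyl-2H-chromen-8-yl]-3,4-dihydro-2H-chromen-4-ol | CC1(C)C=Cc2c(OCOC)ccc([C@H]3C[C@@H](O)c4c(OCOC)cc(OCOC)cc4O3)c2O1
F0 | step 2 | none | none
F3 | step 7 | tert-butyl({2-[(tert-butyldimethylsilyl)oxy]-4,6-bis(methoxymethoxy)phenyl}methoxy)dimethylsilane | CC(C)(C)[Si](C)(C)OCc1c(O[Si](C)(C)C(C)(C)C)cc(OCOC)cc1OCOC
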